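**Plan**

1. Retrosynthesis, last cut first: the four O-benzyl groups and the saturation of the two-carbon bridge are removed, which leads back to a tetra-O-benzyl (E)-stilbene.
2. Three C–C bonds at the central ring A are then cut in one operation (target numbering of ring A: C1 bridge, C2/C6 4-hydroxybenzyl, C3 OH, C4 H, C5 OMe): C2–CH2Ar, C6–CH2Ar and C1–Cα of the bridge. This leaves 1-(benzyloxy)-3-iodo-5-methoxybenzene, two molecules of 4-(benzyloxy)benzyl chloride and 3-(benzyloxy)styrene.
3. Enabling feature: ring A carries at C2/C1/C6 a contiguous ortho/ipso/ortho triad of carbon substituents with two identical benzyl groups flanking the bridge carbon, while C4 between the two oxygens is unsubstituted. This is the retron of a Pd/norbornene (Catellani) ortho,ortho'-dialkylation/ipso-Heck cascade that starts from iodine at C1.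
4. Forward: all benzene rings are bought and none is built. Ring A is O-benzylated and converted from bromide to iodide, and the styrene is made by Wittig methylenation. One flask then attaches both benzyl arms and, last, the ring–bridge bond; hydrogenation completes the route.
5. Stereochemistry: the target has no stereocentre and no stereogenic double bond, so it is a single achiral compound and nothing has to be controlled. The E-alkene made in the key step is erased by the final hydrogenation.

Key step: step 4

Remark: the organopalladium species of the catalytic cycle in step 4 are catalyst-bound; they are described in the Why line and are not numbered as compounds.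

**Route**

Step 1
Reactants: 1 3-bromo-5-methoxyphenol
Product: 2 1-(benzyloxy)-3-bromo-5-methoxybenzene
Conditions: BnBr, K2CO3, DMF, rt
Reagents that add atoms: benzyl bromide, BrCc1ccccc1
Why: Williamson ether synthesis (SN2 alkylation of the phenoxide), which masks the ring-A phenol against O-alkylation by 6 in step 4 with a group that the final hydrogenation removes.

Step 2
Reactants: 2 1-(benzyloxy)-3-bromo-5-methoxybenzene
Product: 3 1-(benzyloxy)-3-iodo-5-methoxybenzene
Conditions: NaI (2 equiv), CuI (5 mol%), trans-N,N'-dimethylcyclohexane-1,2-diamine (10 mol%), 1,4-dioxane, 110 °C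
Reagents that add atoms: sodium iodide, [Na+].[I-]
Why: Copper(I)/diamine-catalysed aromatic Finkelstein halogen exchange, driven by the low solubility of NaBr in dioxane, should give the aryl iodide that the Pd(0)/norbornene manifold of step 4 needs for fast oxidative addition, with the aryl ethers inert.

Step 3
Reactants: 4 3-(benzyloxy)benzaldehyde
Product: 5 3-(benzyloxy)styrene (1-(benzyloxy)-3-ethenylbenzene)
Conditions: Ph3PCH3Br, KOtBu, THF, 0 °C to rt
Reagents that add atoms: methyltriphenylphosphonium bromide, C[P+](c1ccccc1)(c1ccccc1)c1ccccc1.[Br-]
Why: Wittig methylenation of a non-enolisable aryl aldehyde with the non-stabilised ylide generated in the flask, with the benzyl ether inert.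

Step 4
Reactants: 3 1-(benzyloxy)-3-iodo-5-methoxybenzene; 5 3-(benzyloxy)styrene; 6 4-(benzyloxy)benzyl chloride (two molecules are incorporated)
Product: 7 1-(benzyloxy)-2,4-bis[4-(benzyloxy)benzyl]-3-[(E)-2-(3-(benzyloxy)phenyl)ethenyl]-5-methoxybenzene
Conditions: Pd(OAc)2 (10 mol%), P(2-furyl)3 (22 mol%), norbornene (2 equiv), Cs2CO3 (5 equiv), 6 (3 equiv), 5 (2 equiv), MeCN, 85 °C
Reagents that add atoms: none
Why: Proposed new method: Pd(0) inserts into the C–I bond of 3, norbornene undergoes syn-carbopalladation, and carbonate-assisted palladation of an ortho C–H gives a five-membered aryl–norbornyl palladacycle that is alkylated by benzylic chloride 6 through a Pd(IV) intermediate; the same events at the second ortho C–H, β-carbon elimination of norbornene and Mizoroki–Heck insertion/syn-β-hydride elimination with 5 form the aryl–vinyl bond and return Pd(0). The closest known reaction type is the Catellani ortho,ortho'-dialkylation/ipso-Heck reaction of aryl iodides with primary alkyl halides and terminal alkenes, whose secure precedent lies with aryl iodides that have no meta substituents; here each ortho C–H is flanked by OMe or OBn, and the proposal rests on the small in-plane size of alkoxy groups (ortho-alkoxyaryl–palladium species are ordinary) and on their acidifying effect on the flanked C–H in the concerted metalation–deprotonation. No ring is closed and no stereocentre is formed; the E geometry of the alkene follows from syn insertion and syn elimination and is erased in step 5. The step needs chemoselectivity, secured by the reactivity gap between the aryl iodide (chosen by Pd(0)) and the benzylic chloride (chosen by the nucleophilic Pd(II) palladacycle), and site selectivity, secured because only the two positions ortho to iodine are within reach of the norbornyl-bound palladium and both receive the same group, so that the unsymmetrical OMe/OBn pattern raises no regiochemical question. The bridge bond is formed last, from the 2,6-dibenzylated arylpalladium(II) species, because norbornene is expelled only once both ortho positions are filled, so the hindered aryl fragment and the styrene are joined without the hindered aryl halide ever being prepared.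

Step 5
Reactants: 7 1-(benzyloxy)-2,4-bis[4-(benzyloxy)benzyl]-3-[(E)-2-(3-(benzyloxy)phenyl)ethenyl]-5-methoxybenzene
Product: 8 3,3'-dihydroxy-2,6-bis(4-hydroxybenzyl)-5-methoxybibenzyl
Conditions: H2 (1 atm), 10% Pd/C, EtOAc–MeOH, rt
Reagents that add atoms: none
Why: Heterogeneous catalytic hydrogenation should saturate the 1,2-disubstituted stilbene double bond and hydrogenolyse the four aryl benzyl ethers in one operation, while the aryl methyl ether and the diarylmethane C–C bonds are inert to Pd/H2 at room temperature.

**Compound list**

1 | 3-bromo-5-methoxyphenol | COc1cc(O)cc(Br)c1 | starting material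
2 | 1-(benzyloxy)-3-bromo-5-methoxybenzene | COc1cc(Br)cc(OCc2ccccc2)c1 | intermediate
3 | 1-(benzyloxy)-3-iodo-5-methoxybenzene | COc1cc(I)cc(OCc2ccccc2)c1 | intermediate
4 | 3-(benzyloxy)benzaldehyde | O=Cc1cccc(OCc2ccccc2)c1 | starting material
5 | 3-(benzyloxy)styrene | C=Cc1cccc(OCc2ccccc2)c1 | intermediate
6 | 4-(benzyloxy)benzyl chloride | ClCc1ccc(OCc2ccccc2)cc1 | starting material
7 | 1-(benzyloxy)-2,4-bis[4-(benzyloxy)benzyl]-3-[(E)-2-(3-(benzyloxy)phenyl)ethenyl]-5-methoxybenzene | COc1cc(OCc2ccccc2)c(Cc2ccc(OCc3ccccc3)cc2)c(/C=C/c2cccc(OCc3ccccc3)c2)c1Cc1ccc(OCc2ccccc2)cc1 | intermediate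
8 | 3,3'-dihydroxy-2,6-bis(4-hydroxybenzyl)-5-methoxybibenzyl | COc1cc(O)c(Cc2ccc(O)cc2)c(CCc2cccc(O)c2)c1Cc1ccc(O)cc1 | target

**Step count and risks**

Total step count: 5. Longest linear sequence: 4 steps (steps 1, 2, 4, 5); step 3 is a one-step branch.

Steps most likely to fail:

1. Step 4 (Proposed new method). Three processes may defeat it. Palladation of the two ortho C–H bonds, each flanked by an alkoxy group, may be too slow, so that the cascade stops at norbornyl-containing by-products or at the plain Heck product. Pd(0) may insert into the benzylic chloride and consume it in Heck or homocoupling pathways. The final arylpalladium may cyclise onto a flanking benzyl ring before the styrene inserts.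
Fallback (known chemistry): the route sets out from 2. Lewis-acid-catalysed Friedel–Crafts benzylation with 6 (2.2 equiv, catalytic ZnCl2, CH2Cl2, 0 °C to rt) should take place twice, at the two positions para to an alkoxy group and ortho to bromine, and give 1-(benzyloxy)-3-bromo-2,4-bis[4-(benzyloxy)benzyl]-5-methoxybenzene F1. A Mizoroki–Heck reaction of this hindered aryl bromide with 5 (Pd2(dba)3, P(t-Bu)3, Cs2CO3, dioxane, 100 °C) then comes back to the route at 7.

2. Step 5. Saturation of the hindered, twisted stilbene double bond may lag behind, or the fourfold O-debenzylation may stall through poisoning of the catalyst by traces of iodide or phosphine carried over from step 4.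
Fallback: the route sets out from 7. Diimide reduction of the alkene (TsNHNH2, NaOAc, DME–H2O, reflux) should give 1-(benzyloxy)-2,4-bis[4-(benzyloxy)benzyl]-3-[2-(3-(benzyloxy)phenyl)ethyl]-5-methoxybenzene F2. Non-reductive cleavage of the four benzyl ethers with BCl3 and pentamethylbenzene as cation scavenger (CH2Cl2, −78 °C), which spares the aryl methyl ether, comes back to the route at 8.

3. Step 2. The halogen exchange is an equilibrium and may stay incomplete, which leaves aryl bromide that is hard to separate and reacts sluggishly in step 4.
Fallback: the route sets out from 2. Bromine–lithium exchange (n-BuLi, THF, −78 °C) should give [3-(benzyloxy)-5-methoxyphenyl]lithium F3, which is quenched at −78 °C with I2 and comes back to the route at 3.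

**Further compounds**

F1 | step 4 | 1-(benzyloxy)-3-bromo-2,4-bis[4-(benzyloxy)benzyl]-5-methoxybenzene | COc1cc(OCc2ccccc2)c(Cc2ccc(OCc3ccccc3)cc2)c(Br)c1Cc1ccc(OCc2ccccc2)cc1
F2 | step 5 | 1-(benzyloxy)-2,4-bis[4-(benzyloxy)benzyl]-3-[2-(3-(benzyloxy)phenyl)ethyl]-5-methoxybenzene | COc1cc(OCc2ccccc2)c(Cc2ccc(OCc3ccccc3)cc2)c(CCc2cccc(OCc3ccccc3)c2)c1Cc1ccc(OCc2ccccc2)cc1
F3 | step 2 | [3-(benzyloxy)-5-methoxyphenyl]lithium | [Li]c1cc(OC)cc(OCc2ccccc2)c1
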